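Everything rests on cutting the C10–C20 bond. In the target C20 links C10 to the C19 carboxyl oxygen as a δ-lactone fused across ring A, and C19 stands axial on C4, 1,3-diaxial to C10 on the α face; C20 is therefore brought in as an ester substituent on C19 and delivered intramolecularly. In one operation the key step converts a C19 (phenylselanyl)methyl ester into an acyloxymethyl radical that adds to C10 of a ring A 1(10)-en-2-one, forging C10–C20, the lactone ring and the quaternary C10 stereocentre while leaving the C2 carbonyl for the 2β-hydroxyl. The precursor, a 2-oxo-1(10)-ene 19-ester 7-methyl ester, comes from gibberellic acid, which supplies rings B, C, D and the other stereocentres.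

Key step: step 7

**Remarks**

- Gibberellin numbering and α/β descriptors are used: C19 is the α-axial carboxyl carbon on C4, C18 the β-methyl on C4, C20 the carbon on C10, C7 the carboxyl carbon on C6, C13 the tertiary bridgehead carbinol, C16=C17 the exocyclic methylene. Stereocentres not named are those of gibberellic acid.
- Assumption: chloromethyl phenyl selenide is taken as a purchasable reagent.
- The key-step precursor keeps the tertiary 13-hydroxyl free and C7 as its methyl ester. Both are inert to stannyl radicals, and the methyl ester resists every basic step before it, so no protecting-group step is spent.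

**Route**

Step 1
Reactants: 1 gibberellic acid
Product: 2 gibberellic acid 7-methyl ester
Conditions: MeI, KHCO3, DMF, rt
Reagents that add atoms: iodomethane, CI
Why: Carboxylate O-alkylation (SN2 on MeI) under bicarbonate, which is too weak a base to set off the alkali-induced lactone migration of ring A; no stereocentre is touched.

Step 2
Reactants: 2 gibberellic acid 7-methyl ester
Product: 4 2α,3β,13-trihydroxy-20-norgibberella-1(10),16-diene-7,19-dioic acid 7-methyl ester, via 19,2α-lactone isomer 3 (not isolated)
Conditions: NaOH (0.5 M aq.), THF, 0 °C to rt; then HCl (1 M) to pH 3, 0 °C; used directly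
Reagents that add atoms: sodium hydroxide, [Na+].[OH-]
Why: Dilute alkali should first trigger the well-known allylic lactone transposition of gibberellic acid derivatives (the C19 acyloxy group moves from C10 to C2 on the α face as the alkene moves to C1–C10) and then saponify the strained bridged γ-lactone, while the hindered C7 methyl ester resists hydroxide at room temperature; the C2 and C3 carbinol configurations are irrelevant because both are erased in steps 3 and 5.

Step 3
Reactants: 4 2α,3β,13-trihydroxy-20-norgibberella-1(10),16-diene-7,19-dioic acid 7-methyl ester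
Product: 5 3β,13-dihydroxy-2-oxo-20-norgibberella-1(10),16-diene-7,19-dioic acid 7-methyl ester
Conditions: MnO2 (activated, excess), EtOAc–acetone, rt
Reagents that add atoms: none
Why: Allylic alcohol oxidation with MnO2 is selective for the 2-OH flanking the C1–C10 alkene, so the saturated 3-OH and the tertiary 13-OH should stay untouched, and the trans-diol is not set up for glycol cleavage.

Step 4
Reactants: 5 3β,13-dihydroxy-2-oxo-20-norgibberella-1(10),16-diene-7,19-dioic acid 7-methyl ester
Product: 6 3β-acetoxy-13-hydroxy-2-oxo-20-norgibberella-1(10),16-diene-7,19-dioic acid 7-methyl ester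
Conditions: Ac2O, pyridine, 0 °C to rt; then aq. NaHCO3, re-acidify to pH 3
Reagents that add atoms: acetic anhydride, CC(=O)OC(C)=O
Why: Pyridine-mediated O-acetylation of the single secondary hydroxyl turns it into a leaving group for electron-transfer cleavage; the tertiary bridgehead 13-OH is not acylated without DMAP or heat, and the aqueous quench leaves C19 as the free acid.

Step 5
Reactants: 6 3β-acetoxy-13-hydroxy-2-oxo-20-norgibberella-1(10),16-diene-7,19-dioic acid 7-methyl ester
Product: 7 13-hydroxy-2-oxo-20-norgibberella-1(10),16-diene-7,19-dioic acid 7-methyl ester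
Conditions: SmI2 (2.5 equiv), THF–MeOH, −78 °C; then HCl (0.1 M)
Reagents that add atoms: none
Why: SmI2 reductive cleavage of an α-acetoxy ketone (two single-electron transfers expel acetate and MeOH protonates the samarium enolate at C3) is much faster at −78 °C than reduction of the enone, the ester or the acid, and it leaves C3 as a plain methylene.

Step 6
Reactants: 7 13-hydroxy-2-oxo-20-norgibberella-1(10),16-diene-7,19-dioic acid 7-methyl ester; 8 chloromethyl phenyl selenide
Product: 9 7-methyl 19-[(phenylselanyl)methyl] 13-hydroxy-2-oxo-20-norgibberella-1(10),16-diene-7,19-dioate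
Conditions: Cs2CO3 (1.1 equiv), DMF, rt, dark
Reagents that add atoms: chloromethyl phenyl selenide (8), ClC[Se]c1ccccc1
Why: SN2 O-alkylation of the caesium C19 carboxylate by the selenium-activated chloride is insensitive to the crowding around the axial acid, carbonate is too weak to enolise the enone, and any reversible conjugate addition of the carboxylate to C10 is drained by the irreversible alkylation.

Step 7
Reactants: 9 7-methyl 19-[(phenylselanyl)methyl] 13-hydroxy-2-oxo-20-norgibberella-1(10),16-diene-7,19-dioate
Product: 10 13,20-dihydroxy-2-oxogibberell-16-ene-7,19-dioic acid 7-methyl ester 19,20-lactone (C20 on the α face of C10)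
Conditions: Bu3SnH (1.5 equiv) and AIBN (0.2 equiv) by syringe pump, toluene (0.005 M), 110 °C
Reagents that add atoms: none
Why: Bu3Sn• removes PhSe from the O–CH2–SePh carbon, the nucleophilic acyloxymethyl radical so formed attacks the electron-poor β-carbon C10 of the enone, and the resulting C1 radical next to the C2 carbonyl collects hydrogen from Bu3SnH and regenerates Bu3Sn•; the closest known reaction type is the intramolecular Giese-type reductive radical conjugate addition, here in the form of acyloxymethyl radicals from halomethyl or selenomethyl esters closing onto alkenes to give lactones. The δ-lactone (C19, O, C20, C10, C5, C4) closes in the 6-exo-trig mode, C1 lying outside the new ring. The only new stereocentre, quaternary C10, is dictated by the tether: C19 is axial on the α face of C4 and 1,3-diaxial to C10 across ring A, so C20 can bond only to the α face and the bridged lactone must be cis, which is the natural configuration; C1 becomes a methylene and sets no centre. The step needs ring closure to outrun hydrogen transfer to the first radical (from the stannane or by an internal 1,5-shift), a race that ester tethers usually lose because they prefer the non-cyclising rotamer; here the rigid diaxial geometry holds the radical carbon within bonding distance of C10 once the ester rotates, the polarity match of an α-oxygenated radical with an enone speeds the addition, and slow addition of the stannane at 110 °C keeps its concentration low. The free 13-OH, the 16-methylene and the C7 ester are inert to stannyl radicals under these conditions.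

Step 8
Reactants: 10 13,20-dihydroxy-2-oxogibberell-16-ene-7,19-dioic acid 7-methyl ester 19,20-lactone
Product: 11 2β,13,20-trihydroxygibberell-16-ene-7,19-dioic acid 7-methyl ester 19,20-lactone (7-methyl ester of the target)
Conditions: Al(OiPr)3 (3 equiv), iPrOH–toluene, acetone (trace), reflux; then aq. potassium sodium tartrate
Reagents that add atoms: none
Why: Meerwein–Ponndorf–Verley reduction is reversible, so with a trace of acetone and prolonged heating hydride transfer should funnel C2 to the more stable equatorial 2β-alkoxide (the axial 2α-epimer points into the lactone bridge on the α face of ring A), while the hindered C7 ester and the lactone carbonyl flanked by quaternary C4 resist alkoxide exchange.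

Step 9
Reactants: 11 2β,13,20-trihydroxygibberell-16-ene-7,19-dioic acid 7-methyl ester 19,20-lactone
Product: 12 2β,13,20-trihydroxygibberell-16-ene-7,19-dioic acid 19,20-lactone (the target gibberellin)
Conditions: LiSPr (excess), HMPA, rt; then HCl (1 M) to pH 3
Reagents that add atoms: none
Why: Thiolate SN2 dealkylation attacks the unhindered O-methyl carbon and so bypasses the shielded C7 carbonyl, whereas the lactone O–CH2 (C20) is neopentyl and inert to displacement; no stereocentre is involved and acidification releases the acid.

**Compound list**

1 | gibberellic acid (3β,13-dihydroxy-20-norgibberella-1,16-diene-7,19-dioic acid 19,10-lactone) | C=C1C[C@]23C[C@@]1(O)CC[C@H]2[C@]12OC(=O)[C@](C)([C@@H](O)C=C1)[C@H]2[C@@H]3C(=O)O | starting material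
2 | gibberellic acid 7-methyl ester | C=C1C[C@]23C[C@@]1(O)CC[C@H]2[C@]12OC(=O)[C@](C)([C@@H](O)C=C1)[C@H]2[C@@H]3C(=O)OC | intermediate
3 | 3β,13-dihydroxy-20-norgibberella-1(10),16-diene-7,19-dioic acid 7-methyl ester 19,2α-lactone (iso-lactone, not isolated) | C=C1C[C@]23C[C@@]1(O)CC[C@H]2C4=C[C@@H]5[C@H](O)[C@@](C)(C(=O)O5)[C@H]4[C@@H]3C(=O)OC | intermediate
4 | 2α,3β,13-trihydroxy-20-norgibberella-1(10),16-diene-7,19-dioic acid 7-methyl ester | C=C1C[C@]23C[C@@]1(O)CC[C@H]2C4=C[C@@H](O)[C@H](O)[C@@](C)(C(=O)O)[C@H]4[C@@H]3C(=O)OC | intermediate
5 | 3β,13-dihydroxy-2-oxo-20-norgibberella-1(10),16-diene-7,19-dioic acid 7-methyl ester | C=C1C[C@]23C[C@@]1(O)CC[C@H]2C4=CC(=O)[C@H](O)[C@@](C)(C(=O)O)[C@H]4[C@@H]3C(=O)OC | intermediate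
6 | 3β-acetoxy-13-hydroxy-2-oxo-20-norgibberella-1(10),16-diene-7,19-dioic acid 7-methyl ester | C=C1C[C@]23C[C@@]1(O)CC[C@H]2C4=CC(=O)[C@H](OC(C)=O)[C@@](C)(C(=O)O)[C@H]4[C@@H]3C(=O)OC | intermediate
7 | 13-hydroxy-2-oxo-20-norgibberella-1(10),16-diene-7,19-dioic acid 7-methyl ester | C=C1C[C@]23C[C@@]1(O)CC[C@H]2C4=CC(=O)C[C@@](C)(C(=O)O)[C@H]4[C@@H]3C(=O)OC | intermediate
8 | chloromethyl phenyl selenide | ClC[Se]c1ccccc1 | starting material
9 | 7-methyl 19-[(phenylselanyl)methyl] 13-hydroxy-2-oxo-20-norgibberella-1(10),16-diene-7,19-dioate (key-step precursor) | C=C1C[C@]23C[C@@]1(O)CC[C@H]2C4=CC(=O)C[C@@](C)(C(=O)OC[Se]c5ccccc5)[C@H]4[C@@H]3C(=O)OC | intermediate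
10 | 13,20-dihydroxy-2-oxogibberell-16-ene-7,19-dioic acid 7-methyl ester 19,20-lactone, C20 α on C10 (key-step product) | C=C1C[C@]23C[C@@]1(O)CC[C@H]2[C@]12COC(=O)[C@](C)(CC(=O)C1)[C@H]2[C@@H]3C(=O)OC | intermediate
11 | 2β,13,20-trihydroxygibberell-16-ene-7,19-dioic acid 7-methyl ester 19,20-lactone (7-methyl ester of the target) | C=C1C[C@]23C[C@@]1(O)CC[C@H]2[C@]12COC(=O)[C@](C)(C[C@@H](O)C1)[C@H]2[C@@H]3C(=O)OC | intermediate
12 | 2β,13,20-trihydroxygibberell-16-ene-7,19-dioic acid 19,20-lactone (the target gibberellin, number 98 of the gibberellin A series) | C=C1C[C@]23C[C@@]1(O)CC[C@H]2[C@]12COC(=O)[C@](C)(C[C@@H](O)C1)[C@H]2[C@@H]3C(=O)O | target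

**Step count**

Total steps: 9. Longest linear sequence: 9 steps (1 to 12).

**Steps most likely to fail**

1. Step 7. The acyloxymethyl radical may be quenched by hydrogen transfer, from the stannane or by an internal 1,5-shift from C3–H or C5–H, before the ester tether rotates into the rotamer that reaches C10, so that simple reduction outpaces ring closure. The fallback makes the same C10–C20 bond with no hydrogen-atom donor present, by oxidative decarboxylative radical generation. Setting out from 7, O-alkylation with allyl bromoacetate (Cs2CO3, DMF) would give the C19 (allyloxycarbonyl)methyl ester F1. Deallylation with Pd(PPh3)4 (zerovalent palladium) and morpholine in THF would give the C19 carboxymethyl ester F2. Irradiation of F2 with blue light in DMF with the organic photocatalyst 4CzIPN and Cs2CO3 (decarboxylative photoredox Giese cyclisation) should oxidise the carboxylate, lose CO2 to the same acyloxymethyl radical, close the ring at C10 and reduce and protonate the C1 radical, coming back to the route at 10.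

2. Step 8. Equilibration may be too slow to override the kinetically preferred hydride delivery to the open β face, leaving the axial 2α-alcohol, or the aluminium alkoxide may exchange the ester groups. The fallback replaces thermodynamic control by kinetic reduction and inversion. Setting out from 10, LiBH(s-Bu)3 (THF, −78 °C) should deliver hydride to the β face and give the axial 2α-alcohol F3. Mitsunobu inversion (PPh3, DIAD, 4-nitrobenzoic acid, toluene), which displaces the axial leaving group from the β side, would give the 2β-(4-nitrobenzoate) F4. Methanolysis (K2CO3, MeOH) would come back to the route at 11.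

3. Step 9. The thiolate may open the δ-lactone in competition with the slow SN2 demethylation of the hindered ester. The fallback is global saponification followed by relactonisation. Setting out from 11, KOH (2 M) in aqueous MeOH at reflux would hydrolyse the C7 ester and open the lactone. Acidification to pH 3 would give the 20-hydroxy-7,19-dioic acid F5, whose axial C19 acid and C20 alcohol should relactonise on standing in the acidic extract, coming back to the route at 12.

**Further compounds**

F1 | step 7 | 7-methyl 19-[(allyloxycarbonyl)methyl] 13-hydroxy-2-oxo-20-norgibberella-1(10),16-diene-7,19-dioate | C=C1C[C@]23C[C@@]1(O)CC[C@H]2C4=CC(=O)C[C@@](C)(C(=O)OCC(=O)OCC=C)[C@H]4[C@@H]3C(=O)OC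
F2 | step 7 | 7-methyl 19-(carboxymethyl) 13-hydroxy-2-oxo-20-norgibberella-1(10),16-diene-7,19-dioate | C=C1C[C@]23C[C@@]1(O)CC[C@H]2C4=CC(=O)C[C@@](C)(C(=O)OCC(=O)O)[C@H]4[C@@H]3C(=O)OC
F3 | step 8 | 2α,13,20-trihydroxygibberell-16-ene-7,19-dioic acid 7-methyl ester 19,20-lactone | C=C1C[C@]23C[C@@]1(O)CC[C@H]2[C@]12COC(=O)[C@](C)(C[C@H](O)C1)[C@H]2[C@@H]3C(=O)OC
F4 | step 8 | 2β-(4-nitrobenzoyloxy)-13,20-dihydroxygibberell-16-ene-7,19-dioic acid 7-methyl ester 19,20-lactone | C=C1C[C@]23C[C@@]1(O)CC[C@H]2[C@]12COC(=O)[C@](C)(C[C@@H](OC(=O)c4ccc(cc4)[N+](=O)[O-])C1)[C@H]2[C@@H]3C(=O)OC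
F5 | step 9 | 2β,13,20-trihydroxygibberell-16-ene-7,19-dioic acid (open-lactone form of the target) | C=C1C[C@]23C[C@@]1(O)CC[C@H]2[C@]1(CO)C[C@H](O)C[C@@](C)(C(=O)O)[C@H]1[C@@H]3C(=O)O
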